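**Plan** (oxolane numbering: O1, C2 pentyl, C3 ester, C4 CH2, C5 side chain, C1' carbinol carbon)
- **Cuts, in retrosynthetic order:** C1'–C2' (oxolane-carbaldehyde + non-8-enyl Grignard reagent). Then O1–C5, with O1 re-attached to C1', which turns the oxolane into a 3,4-dihydro-2H-pyran. Then the C3–O ester bond, and finally the pyran back to a 2-acylfuran.
- **Enabling feature:** ring O1 and the carbinol oxygen sit on adjacent carbons (O1–C5–C1'–O), and C4 is a bare CH2. This is the signature of a 1,2-shift of a pyran oxygen from C1' to C5, so a six-membered ring O1/C2/C3/C4/C5/C1' can contract and extrude C1' as a formyl group.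
- **Forward order of rings:** furan (five atoms) → Achmatowicz pyranone (six) → 3-deoxyglycal-type dihydropyran → oxidative contraction to the oxolane (five). The C9 chain with the terminal alkene is joined last, and no protecting group is used.
- **Stereochemistry:** C2 comes from asymmetric transfer hydrogenation. C3 comes from substrate-controlled 1,2-reduction and then Mitsunobu inversion with myristic acid itself. C5 comes from anti attack of the iodane followed by invertive O-shift. C1' comes from Cram-chelate addition.

Key step: step 7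

Assumption: 1-(furan-2-yl)hexan-1-one (2-hexanoylfuran, a catalogued flavour compound) is taken as purchasable.

Step 1
Reactants: 1 1-(furan-2-yl)hexan-1-one
Product: 2 (S)-1-(furan-2-yl)hexan-1-ol
Conditions: RuCl(p-cymene)[(S,S)-TsDPEN] (0.5 mol %), HCO2H/Et3N 5:2, rt
Reagents that add atoms: none
Why: Noyori asymmetric transfer hydrogenation of a heteroaryl alkyl ketone, in which the (S,S)-ligand should deliver hydride to the Re face through the CH–π-organised six-membered transition state and so set the S carbinol centre (later C2).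

Step 2
Reactants: 2 (S)-1-(furan-2-yl)hexan-1-ol
Product: 3 (2S)-6-hydroxy-2-pentyl-2H-pyran-3(6H)-one (anomeric mixture)
Conditions: mCPBA, CH2Cl2, 0 °C to rt
Reagents that add atoms: mCPBA, O=C(OO)c1cccc(Cl)c1
Why: Achmatowicz rearrangement, in which peracid oxidation dearomatises the furan to the ene-dicarbonyl and the carbinol oxygen closes on the aldehyde carbon to the six-membered hemiacetal, leaving the C–O stereocentre untouched.

Step 3
Reactants: 3 (2S)-6-hydroxy-2-pentyl-2H-pyran-3(6H)-one
Product: 4 (2S)-2-pentyl-2H-pyran-3(6H)-one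
Conditions: Et3SiH, CF3CO2H, CH2Cl2, −40 to 0 °C
Reagents that add atoms: none
Why: Ionic hydrogenation (acid ionises the hemiacetal and the silane reduces the oxocarbenium ion at the acetal carbon), a standard follow-up of the Achmatowicz reaction that leaves the enone and C2 intact.

Step 4
Reactants: 4 (2S)-2-pentyl-2H-pyran-3(6H)-one
Product: 5 (2S,3R)-2-pentyl-3,6-dihydro-2H-pyran-3-ol
Conditions: NaBH4, CeCl3·7H2O, MeOH, −78 °C
Reagents that add atoms: none
Why: Luche 1,2-reduction, in which axial hydride attack on the half-chair with equatorial pentyl should give the equatorial alcohol trans to pentyl, so C2 controls C3.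

Step 5
Reactants: 5 (2S,3R)-2-pentyl-3,6-dihydro-2H-pyran-3-ol; 6 tetradecanoic acid (myristic acid)
Product: 7 (2S,3S)-2-pentyl-3,6-dihydro-2H-pyran-3-yl tetradecanoate
Conditions: PPh3, DIAD, THF, 0 °C to rt
Reagents that add atoms: none
Why: Mitsunobu esterification, in which SN2 displacement of the oxyphosphonium ion by myristate inverts C3 to the cis (3S) configuration and installs the final acyl group in the same operation.

Step 6
Reactants: 7 (2S,3S)-2-pentyl-3,6-dihydro-2H-pyran-3-yl tetradecanoate
Product: 8 (2S,3S)-2-pentyl-3,4-dihydro-2H-pyran-3-yl tetradecanoate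
Conditions: RuHCl(CO)(PPh3)3 (5 mol %), toluene, 80 °C
Reagents that add atoms: none
Why: Metal-hydride catalysed allyl ether to enol ether isomerisation (hydrometalation/β-hydride elimination), driven by conjugation of the new double bond with the ring oxygen; Ru should add at the alkene carbon remote from branched C3, and no stereocentre is touched.

Step 7
Reactants: 8 (2S,3S)-2-pentyl-3,4-dihydro-2H-pyran-3-yl tetradecanoate
Product: 10 (2S,3S,5R)-5-formyl-2-pentyloxolan-3-yl tetradecanoate, via iodane adduct 9 (not isolated)
Conditions: PhI(OH)OTs (1.1 equiv), 4 Å MS, MeCN, −20 to 0 °C; aq NaHCO3 work-up, product used at once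
Reagents that add atoms: [hydroxy(tosyloxy)iodo]benzene, OI(c1ccccc1)OS(=O)(=O)c1ccc(C)cc1
Why: Oxidative ring contraction of a cyclic enol ether by a trivalent iodine electrophile: the iodane adds to the nucleophilic β-carbon (pyran C5) and its hydroxide ends on pyran C6 to give the trans adduct 9, and in the chair with pentyl and the iodanyl group equatorial the C5–I bond is antiperiplanar to the ring O1–C6 bond, so O1 shifts from C6 to C5 while PhI leaves and the hemiacetal OH collapses to the aldehyde. The closest known reaction types are the contraction of glycals to 2,5-anhydro-aldoses with Tl(NO3)3 or PhI(OH)OTs and the nitrous acid deamination of 2-amino-2-deoxypyranoses. The oxolane closes by intramolecular SN2 displacement (formally 5-exo-tet, through a 1-oxoniabicyclo[3.1.0]hexane-like array), and the old pyran C6 is extruded as the formyl carbon. The one new stereocentre, oxolane C5, is fixed by two stereospecific events, namely iodane attack on the face opposite to the pseudoaxial acyloxy group and the pentyl group, then inversion by O1, which together should place the formyl group trans to pentyl. The step needs facial selectivity, migration of O1 rather than H or OH, and chemoselectivity: the cis C2/C3 substituents secure the first, the equatorial C–I bond secures the second, and the third is given because the enol ether is the only alkene present at this stage.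

Step 8
Reactants: 11 9-bromonon-1-ene
Product: 12 non-8-en-1-ylmagnesium bromide (ether solution)
Conditions: Mg turnings, I2 (crystal), Et2O, reflux
Reagents that add atoms: magnesium, [Mg]
Why: Grignard reagent formation from a primary bromide, in which the remote terminal alkene is too far away (a nine-membered ring would be needed) to cyclise on the transient radical.

Step 9
Reactants: 10 (2S,3S,5R)-5-formyl-2-pentyloxolan-3-yl tetradecanoate; 12 non-8-en-1-ylmagnesium bromide
Product: 13 (2S,3S,5R)-5-[(1R)-1-hydroxydec-9-en-1-yl]-2-pentyloxolan-3-yl tetradecanoate (target)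
Conditions: MgBr2·OEt2, CH2Cl2, −78 °C, then 12 in Et2O, −78 °C; H2O quench
Reagents that add atoms: none
Why: Chelation-controlled (Cram chelate) Grignard addition, in which magnesium bridges the aldehyde oxygen and O1 and the nucleophile enters from the side of the C5–H, which should give the threo (1'R) carbinol; the aldehyde reacts far faster than the ester at −78 °C.

**Compound list**
1 | 1-(furan-2-yl)hexan-1-one | CCCCCC(=O)c1ccco1 | starting material
2 | (S)-1-(furan-2-yl)hexan-1-ol | CCCCC[C@H](O)c1ccco1 | intermediate
3 | (2S)-6-hydroxy-2-pentyl-2H-pyran-3(6H)-one | CCCCC[C@@H]1OC(O)C=CC1=O | intermediate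
4 | (2S)-2-pentyl-2H-pyran-3(6H)-one | CCCCC[C@@H]1OCC=CC1=O | intermediate
5 | (2S,3R)-2-pentyl-3,6-dihydro-2H-pyran-3-ol | CCCCC[C@@H]1OCC=C[C@H]1O | intermediate
6 | tetradecanoic acid | CCCCCCCCCCCCCC(=O)O | starting material
7 | (2S,3S)-2-pentyl-3,6-dihydro-2H-pyran-3-yl tetradecanoate | CCCCC[C@@H]1OCC=C[C@@H]1OC(=O)CCCCCCCCCCCCC | intermediate
8 | (2S,3S)-2-pentyl-3,4-dihydro-2H-pyran-3-yl tetradecanoate | CCCCC[C@@H]1OC=CC[C@@H]1OC(=O)CCCCCCCCCCCCC | intermediate
9 | (2S,3S,5S,6S)-6-hydroxy-2-pentyl-5-[phenyl(tosyloxy)-λ3-iodanyl]oxan-3-yl tetradecanoate | CCCCC[C@@H]1O[C@H](O)[C@@H](I(c2ccccc2)OS(=O)(=O)c2ccc(C)cc2)C[C@@H]1OC(=O)CCCCCCCCCCCCC | intermediate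
10 | (2S,3S,5R)-5-formyl-2-pentyloxolan-3-yl tetradecanoate | O=C[C@H]1C[C@H](OC(=O)CCCCCCCCCCCCC)[C@H](CCCCC)O1 | intermediate
11 | 9-bromonon-1-ene | C=CCCCCCCCBr | starting material
12 | non-8-en-1-ylmagnesium bromide | C=CCCCCCCC[Mg]Br | intermediate
13 | (2S,3S,5R)-5-[(1R)-1-hydroxydec-9-en-1-yl]-2-pentyloxolan-3-yl tetradecanoate | C=CCCCCCCC[C@@H](O)[C@H]1C[C@H](OC(=O)CCCCCCCCCCCCC)[C@H](CCCCC)O1 | target

Total steps: 9. Longest linear sequence: 8 (steps 1 to 7 and 9).

**Steps most likely to fail**

**Step 7.**
- What may go wrong: incomplete facial selectivity of the iodane attack, capture of the adduct by tosylate instead of the O-shift, or acid-induced epimerisation of the aldehyde.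
- Fallback (from 8, back at 10), which moves control of C5 from the substrate to a catalyst. The enol ether is hydrated with PPTS in wet THF to the lactol (2S,3S)-6-hydroxy-2-pentyloxan-3-yl tetradecanoate F1.
- The open hydroxy-aldehyde form of F1 undergoes enamine-catalysed α-chlorination. The reagents are N-chlorosuccinimide and the enantiomer of 2,5-diphenylpyrrolidine that gives the 2S chloride. The product is the chloro lactol (2S,3S,5S)-5-chloro-6-hydroxy-2-pentyloxan-3-yl tetradecanoate F2.
- Ag2O/AgOTf in THF then triggers the same invertive contraction of the six-membered lactol to 10.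

**Step 6.**
- What may go wrong: double-bond migration toward the ester-bearing carbon, or loss of the allylic ester by β-acyloxy elimination from the ruthenium alkyl.
- Fallback (from 3, back at 8), which reaches the enol ether by elimination instead of isomerisation. Acid-catalysed acetalisation with MeOH gives (2S)-6-methoxy-2-pentyl-2H-pyran-3(6H)-one F3.
- H2 over Pd/C then gives (2S)-6-methoxy-2-pentyloxan-3-one F4.
- Equatorial hydride attack by LiBH(s-Bu)3 at −78 °C gives the axial, cis alcohol (2S,3S)-6-methoxy-2-pentyloxan-3-ol F5.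
- Tetradecanoyl chloride in pyridine gives (2S,3S)-6-methoxy-2-pentyloxan-3-yl tetradecanoate F6.
- TMSOTf/iPr2NEt in CH2Cl2 finally eliminates the methoxy group to give 8.

**Step 9.**
- What may go wrong: incomplete chelation and hence poor facial selectivity at the aldehyde.
- Fallback (from 10, back at 13), which sets C1' by reduction instead of addition. Addition of 12 without additive gives the C1'-epimeric carbinols F7.
- Dess–Martin oxidation gives the ketone (2S,3S,5R)-5-(dec-9-enoyl)-2-pentyloxolan-3-yl tetradecanoate F8.
- LiBH(s-Bu)3 at −78 °C should attack anti to the C5–O1 bond (polar Felkin–Anh) and give the threo alcohol 13 without touching the ester.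

**Further compounds**
F1 | step 7 | (2S,3S)-6-hydroxy-2-pentyloxan-3-yl tetradecanoate | CCCCC[C@@H]1OC(O)CC[C@@H]1OC(=O)CCCCCCCCCCCCC
F2 | step 7 | (2S,3S,5S)-5-chloro-6-hydroxy-2-pentyloxan-3-yl tetradecanoate | CCCCC[C@@H]1OC(O)[C@@H](Cl)C[C@@H]1OC(=O)CCCCCCCCCCCCC
F3 | step 6 | (2S)-6-methoxy-2-pentyl-2H-pyran-3(6H)-one | CCCCC[C@@H]1OC(OC)C=CC1=O
F4 | step 6 | (2S)-6-methoxy-2-pentyloxan-3-one | CCCCC[C@@H]1OC(OC)CCC1=O
F5 | step 6 | (2S,3S)-6-methoxy-2-pentyloxan-3-ol | CCCCC[C@@H]1OC(OC)CC[C@@H]1O
F6 | step 6 | (2S,3S)-6-methoxy-2-pentyloxan-3-yl tetradecanoate | CCCCC[C@@H]1OC(OC)CC[C@@H]1OC(=O)CCCCCCCCCCCCC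
F7 | step 9 | (2S,3S,5R)-5-(1-hydroxydec-9-en-1-yl)-2-pentyloxolan-3-yl tetradecanoate, C1' epimers | C=CCCCCCCCC(O)[C@H]1C[C@H](OC(=O)CCCCCCCCCCCCC)[C@H](CCCCC)O1
F8 | step 9 | (2S,3S,5R)-5-(dec-9-enoyl)-2-pentyloxolan-3-yl tetradecanoate | C=CCCCCCCCC(=O)[C@H]1C[C@H](OC(=O)CCCCCCCCCCCCC)[C@H](CCCCC)O1
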